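Millimolar is my unit of account: a flask's target is paid for in coupling partner.

in all of them: starting material 0.0020 M

| run | coupling partner | protic impurity | temperature | remark | time |
|---|---|---|---|---|---|
| Sunday's | 3 mM | 0.10 mM | 120 °C | run made earlier |  |
| dawn | 2.00 mM | 0.100 mM | 120 °C |  | 3.0 min |
| spring | 2.00 mM | 0.100 mM | 140 °C |  | 3.0 min |
| midnight | 2.00 mM | 0.100 mM | 100 °C |  | 3.0 min |
| winter | 2.00 mM | 0.100 mM |  | at 140 °C until 2.0 min, from then on at 100 °C | 3.0 min |

Sunday's run (percent of the starting material charged)

| time / s | target / % | starting material / % |
|---|---|---|
| 10.0 | 50.6 | 13.2 |
| 20.0 | 61.2 | 2.5 |
| 30.0 | 62.2 | 0 |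
| 40.0 | 61.1 | 0.4 |
| 50.0 | 62.2 | 0 |

(each reading ± 0.5 percentage points)

- steps thought possible: coupling partner + intermediate -> target; coupling partner -> decomposed reagent; coupling partner + protic impurity -> quenched reagent; starting material -> intermediate
- the earlier runs do not show what temperature does; that part of a forecast is a guess

1. the best flask by amount of target, in percent of the starting material charged; "all alike" if 1.5 percentage points covers them all (dawn / spring / midnight / winter / all alike)
2. amount of target at the end, in percent of the starting material charged, dawn
3. amount of target at the end, in percent of the starting material charged, spring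
4. amount of target at the end, in percent of the starting material charged, midnight
5. amount of target at the end, in percent of the starting material charged, winter

In Sunday's run the target levels off at 61.8 %, while starting material reads 0 % at 30.0 s. I place the remaining 38.2 % in intermediate. Target stands still with intermediate present, and coupling needs partner. So I count the usable partner as consumed, taking one partner per protic impurity:

usable partner = 3 mM − 0.10 mM = 2.90 mM; into target, 1.24 mM

The bench rule is a fixed share of usable partner, here 0.426. For dawn, with 1.90 mM usable, that gives 40.5 %.

The rule has a border. Usable partner per starting material is 1.45 in Sunday's run, but in dawn it is less, 0.950. So dawn's [intermediate] should stay higher. If each step runs as written, [coupling partner] cancels from the split between coupling and decomposition, and [intermediate] sets it. A fixed share therefore holds while [intermediate] barely moves.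

I carry the crossing instead: the [intermediate] at which coupling and decomposition each take half of the partner. Its inverse is a selectivity factor. Taking [intermediate] as charge minus target and integrating gives:

partner spent = [target] + crossing × ln(charge / (charge − [target])), with charge the starting material charged

Sunday's run gives crossing = 1.73 mM

This is a working value, since it also absorbs the seconds in which intermediate is still forming.

The forecast picks midnight. It gives dawn 45 % (41 % to 49 %), spring 40 % (27 % to 52 %), midnight 50 % (33 % to 68 %) and winter 40 % (27 % to 52 %). Its temperature ground is a stated guess: “cooler favours coupling”. My line bills the forecast's dawn at 1.93 mM against 1.90 mM usable, so I stand slightly below it.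

Midnight is best at 51.5 %, with dawn at 44.8 %, spring at 37.1 % and winter at 37.1 %. The forecast's pick stands. Winter's partner reads 0 % at 2.00 min, and its target already stands at 37.1 % there. Dawn's result bills 1.92 mM on Sunday's crossing, against 1.90 mM usable. The same line on spring's result gives a crossing of 2.50 mM, higher than the 1.73 mM from Sunday's readings.

    coupling partner + intermediate → target (k = 61.8 M⁻¹ s⁻¹, Ea = 51.0 kJ mol⁻¹)
    coupling partner → decomposed reagent (k = 0.0226 s⁻¹, Ea = 92.0 kJ mol⁻¹)
    coupling partner + protic impurity → quenched reagent (k = 1140 M⁻¹ s⁻¹, Ea = 56.0 kJ mol⁻¹)
    starting material → intermediate (k = 0.0390 s⁻¹, Ea = 101 kJ mol⁻¹)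
    (constants at 100 °C)

The neighbour is spring with 0.0012 M of coupling partner, so 1.10 mM is usable, and I keep spring's crossing for it. While the target's share is small, the line shortens to usable partner over charge plus crossing, which gives about 24.4 %. The computed flask gives 22.7 %.

The readings come from a simulation from invented constants, noise included.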